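**Retrosynthetic overview**
- The target is an oxolane (O1, C2–C5) with the 3,4,5-trimethoxyphenyl ring on C2, CH2OH (C9) on C3 and an arylmethyl group (C7') on C4, 2,3-trans and 3,4-cis. C4–H is traced back to hydrogenation of a C4=C7' benzylidene from the face opposite the C3 arm, C9 to an ester, and that ester to a C3 malonate.
- The feature the plan rests on: O1–C5–C4–C7' is the O–CH2–C≡C chain of propargyl alcohol, C2–C3–C9 is an arylidene malonate short of one ester, and C7' carries an aryl ring that an aryl iodide can deliver.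
- Key disconnection: O1–C2, C3–C4 and C7'–aryl are cut together (alkoxide conjugate addition, carbopalladation, aryl coupling). The oxolane is the only ring formed; it closes in this step by 5-exo-dig attack, and C2 is set there.
- The benzylidene malonate comes from a Knoevenagel condensation. C3 is set by equilibration after loss of one ester, C4 by the hydrogenation.

Key step: step 2

Assumption: the sense of induction of the chiral palladium complex in step 2 cannot be predicted; the route is written with whichever enantiomer of DTBM-SEGPHOS favours the 2S coupling product.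

**Route**

Step 1
Reactants: 1 3,4,5-trimethoxybenzaldehyde; 2 dimethyl malonate
Product: 3 dimethyl 2-(3,4,5-trimethoxybenzylidene)malonate
Conditions: piperidine (0.1 equiv), AcOH (0.1 equiv), toluene, reflux, Dean–Stark
Reagents that add atoms: none
Why: Knoevenagel condensation, in which amine-catalysed addition of the malonate to the aldehyde and dehydration are driven to completion by azeotropic removal of water; no stereocentre is formed.

Step 2
Reactants: 3 dimethyl 2-(3,4,5-trimethoxybenzylidene)malonate; 4 propargyl alcohol; 5 4-iodo-1,2-dimethoxybenzene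
Product: 8 dimethyl (2S,4Z)-4-(3,4-dimethoxybenzylidene)-2-(3,4,5-trimethoxyphenyl)oxolane-3,3-dicarboxylate, via lithium prop-2-yn-1-olate 6 (not isolated), via lithium malonate oxa-Michael adduct 7 (not isolated)
Conditions: 4 (1.3 equiv), n-BuLi (1.2 equiv), THF, −78 to 0 °C; then 3, 5 (1.2 equiv), Pd2(dba)3 (2.5 mol %), DTBM-SEGPHOS (6 mol %, its enantiomer chosen for the 2S configuration of 8), DMSO–THF, 0 °C to rt
Reagents that add atoms: none
Why: Proposed new method: alkoxide 6 adds reversibly to the benzylidene malonate 3 (O1–C2) to give the malonate anion 7 as a rapidly interconverting pair of enantiomers, while oxidative addition of 5 to the zerovalent palladium–bisphosphine complex gives an arylpalladium iodide that, after loss of iodide in DMSO, binds the alkyne of 7. The malonate carbon then attacks the activated alkyne anti to palladium in a 5-exo-dig closure of the oxolane (C3–C4), and reductive elimination from the vinyl(aryl)palladium species forms the C7'–aryl bond and returns zerovalent palladium. The closest known reaction types are the racemic palladium-mediated three-component coupling of propargyl alkoxides, alkylidene malonates and aryl halides and the enantioselective Conia-ene-type cyclisation of 1,3-dicarbonyl nucleophiles onto alkynes under cationic palladium–bisphosphine catalysis; the new demand is that the chiral complex discriminates between the two enantiomers of 7. C2 is therefore set by a dynamic kinetic resolution, the two diastereomeric cyclisation transition states differing in the contact between the C2 aryl group and the bulky P-aryl groups of the ligand, and it cannot erode afterwards because C3 of 8 is quaternary and no retro-addition is possible. The step needs 5-exo over 6-endo closure, which the short O–CH2 tether to a terminal alkyne secures, and the Z alkene, which follows from anti attack and stereoretentive reductive elimination. Chemoselectivity rests on the aryl iodide being the only carbon–halogen bond present.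

Step 3
Reactants: 8 dimethyl (2S,4Z)-4-(3,4-dimethoxybenzylidene)-2-(3,4,5-trimethoxyphenyl)oxolane-3,3-dicarboxylate
Product: 9 methyl (2R,3R,4Z)-4-(3,4-dimethoxybenzylidene)-2-(3,4,5-trimethoxyphenyl)oxolane-3-carboxylate (2,3-trans)
Conditions: LiCl (2 equiv), H2O (2 equiv), DMSO, 140 °C
Reagents that add atoms: none
Why: Krapcho dealkoxycarbonylation, in which chloride dealkylates one methyl ester, the carboxylate loses CO2 and the dienolate is protonated at C3, the doubly activated C3–H then equilibrating in the hot medium to the more stable 2,3-trans ester (this sets C3), while C2 should hold because ring opening from the enolate would be a disfavoured retro-5-endo-trig elimination.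

Step 4
Reactants: 9 methyl (2R,3R,4Z)-4-(3,4-dimethoxybenzylidene)-2-(3,4,5-trimethoxyphenyl)oxolane-3-carboxylate
Product: 10 [(2R,3S,4Z)-4-(3,4-dimethoxybenzylidene)-2-(3,4,5-trimethoxyphenyl)oxolan-3-yl]methanol
Conditions: LiAlH4 (1.2 equiv), THF, −20 to 0 °C; aq. KNaC4H4O6 work-up
Reagents that add atoms: none
Why: Hydride reduction of the ester by LiAlH4 at low temperature is faster than enolisation of the allylic C3–H, so the primary alcohol should form with C3 and the exocyclic alkene unchanged.

Step 5
Reactants: 10 [(2R,3S,4Z)-4-(3,4-dimethoxybenzylidene)-2-(3,4,5-trimethoxyphenyl)oxolan-3-yl]methanol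
Product: 11 tert-butyl{[(2R,3S,4Z)-4-(3,4-dimethoxybenzylidene)-2-(3,4,5-trimethoxyphenyl)oxolan-3-yl]methoxy}diphenylsilane
Conditions: TBDPSCl (1.2 equiv), imidazole (2.5 equiv), DMF, 0 °C to rt
Reagents that add atoms: tert-butyl(chloro)diphenylsilane (TBDPSCl), CC(C)(C)[Si](Cl)(c1ccccc1)c1ccccc1
Why: Imidazole-promoted silylation of a primary alcohol, which removes a hydroxyl that could steer hydrogen to its own face and makes the C3 arm large for the next step.

Step 6
Reactants: 11 tert-butyl{[(2R,3S,4Z)-4-(3,4-dimethoxybenzylidene)-2-(3,4,5-trimethoxyphenyl)oxolan-3-yl]methoxy}diphenylsilane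
Product: 12 tert-butyl{[(2R,3S,4S)-4-(3,4-dimethoxybenzyl)-2-(3,4,5-trimethoxyphenyl)oxolan-3-yl]methoxy}diphenylsilane
Conditions: H2 (1 atm), 10% Pd/C, pyridine (0.5 equiv), EtOAc, rt
Reagents that add atoms: none
Why: Heterogeneous catalytic hydrogenation should add both hydrogens syn from the alkene face opposite the adjacent CH2OTBDPS arm, placing H4 cis to H3 and the benzyl group cis to the C3 arm (C4 = S), with pyridine added as a catalyst modifier that suppresses hydrogenolysis of the benzylic C2–O1 bond.

Step 7
Reactants: 12 tert-butyl{[(2R,3S,4S)-4-(3,4-dimethoxybenzyl)-2-(3,4,5-trimethoxyphenyl)oxolan-3-yl]methoxy}diphenylsilane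
Product: 13 [(2R,3S,4S)-4-(3,4-dimethoxybenzyl)-2-(3,4,5-trimethoxyphenyl)oxolan-3-yl]methanol (target, CNP0107562.1)
Conditions: TBAF (1.2 equiv), THF, 0 °C to rt
Reagents that add atoms: none
Why: Fluoride-mediated cleavage of the silyl ether under non-acidic conditions should free the primary alcohol without touching the acid-sensitive benzylic C2–O1 ether or any stereocentre.

**Compound list**
1 | 3,4,5-trimethoxybenzaldehyde | COc1cc(C=O)cc(OC)c1OC | starting material
2 | dimethyl malonate | COC(=O)CC(=O)OC | starting material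
3 | dimethyl 2-(3,4,5-trimethoxybenzylidene)malonate | COC(=O)C(=Cc1cc(OC)c(OC)c(OC)c1)C(=O)OC | intermediate
4 | propargyl alcohol (prop-2-yn-1-ol) | C#CCO | starting material
5 | 4-iodo-1,2-dimethoxybenzene | COc1ccc(I)cc1OC | starting material
6 | lithium prop-2-yn-1-olate | [Li+].[O-]CC#C | intermediate
7 | lithium enolate of dimethyl 2-[(prop-2-yn-1-yloxy)(3,4,5-trimethoxyphenyl)methyl]malonate (oxa-Michael adduct, both enantiomers interconverting) | [Li+].[O-]C(OC)=C(C(=O)OC)C(OCC#C)c1cc(OC)c(OC)c(OC)c1 | intermediate
8 | dimethyl (2S,4Z)-4-(3,4-dimethoxybenzylidene)-2-(3,4,5-trimethoxyphenyl)oxolane-3,3-dicarboxylate | COC(=O)C1(C(=O)OC)[C@H](c2cc(OC)c(OC)c(OC)c2)OC/C1=C\c1ccc(OC)c(OC)c1 | intermediate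
9 | methyl (2R,3R,4Z)-4-(3,4-dimethoxybenzylidene)-2-(3,4,5-trimethoxyphenyl)oxolane-3-carboxylate | COC(=O)[C@H]1[C@H](c2cc(OC)c(OC)c(OC)c2)OC/C1=C\c1ccc(OC)c(OC)c1 | intermediate
10 | [(2R,3S,4Z)-4-(3,4-dimethoxybenzylidene)-2-(3,4,5-trimethoxyphenyl)oxolan-3-yl]methanol | OC[C@H]1[C@H](c2cc(OC)c(OC)c(OC)c2)OC/C1=C\c1ccc(OC)c(OC)c1 | intermediate
11 | tert-butyl{[(2R,3S,4Z)-4-(3,4-dimethoxybenzylidene)-2-(3,4,5-trimethoxyphenyl)oxolan-3-yl]methoxy}diphenylsilane | CC(C)(C)[Si](OC[C@H]1[C@H](c2cc(OC)c(OC)c(OC)c2)OC/C1=C\c1ccc(OC)c(OC)c1)(c1ccccc1)c1ccccc1 | intermediate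
12 | tert-butyl{[(2R,3S,4S)-4-(3,4-dimethoxybenzyl)-2-(3,4,5-trimethoxyphenyl)oxolan-3-yl]methoxy}diphenylsilane | COc1ccc(C[C@@H]2CO[C@@H](c3cc(OC)c(OC)c(OC)c3)[C@@H]2CO[Si](c4ccccc4)(c4ccccc4)C(C)(C)C)cc1OC | intermediate
13 | [(2R,3S,4S)-4-(3,4-dimethoxybenzyl)-2-(3,4,5-trimethoxyphenyl)oxolan-3-yl]methanol | COc1ccc(C[C@@H]2CO[C@@H](c3cc(OC)c(OC)c(OC)c3)[C@@H]2CO)cc1OC | target

**Step count**
Total: 7 steps. Longest linear sequence: 7 steps (1 to 13).

**Steps most likely to fail**

1. Step 2 (proposed new method). The chiral palladium centre sits on the alkyne face remote from C2, so discrimination between the two enantiomers of the adduct may be poor. The bisphosphine complex may also be slow to free a coordination site for the alkyne, which would let copper-free alkynylation of the aryl iodide or ester exchange by the alkoxide compete. The fallback uses known chemistry, sets out from 3 (with 4 and 5) and comes back at 10. The racemic coupling with n-BuLi and Pd(PPh3)4 in THF–DMSO should give racemic dimethyl (4Z)-4-(3,4-dimethoxybenzylidene)-2-(3,4,5-trimethoxyphenyl)oxolane-3,3-dicarboxylate F1. LiCl in wet DMSO as in step 3 should give racemic methyl (2R*,3R*,4Z)-4-(3,4-dimethoxybenzylidene)-2-(3,4,5-trimethoxyphenyl)oxolane-3-carboxylate F2, and LiAlH4 as in step 4 racemic [(2R*,3S*,4Z)-4-(3,4-dimethoxybenzylidene)-2-(3,4,5-trimethoxyphenyl)oxolan-3-yl]methanol F3. F3 is then resolved by lipase-catalysed acylation (Pseudomonas cepacia lipase or Candida antarctica lipase B, vinyl acetate, t-BuOMe, rt), run past half conversion. If the enzyme acylates the unwanted antipode, [(2S,3R,4Z)-4-(3,4-dimethoxybenzylidene)-2-(3,4,5-trimethoxyphenyl)oxolan-3-yl]methyl acetate F4 is removed by chromatography and the remaining alcohol is 10. If it acylates the wanted antipode, [(2R,3S,4Z)-4-(3,4-dimethoxybenzylidene)-2-(3,4,5-trimethoxyphenyl)oxolan-3-yl]methyl acetate F5 is collected and methanolysed (K2CO3, MeOH) to 10.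

2. Step 3. The dienolate formed after loss of CO2 may be protonated at C7', or the product may isomerise, so that the exocyclic alkene moves into conjugation with the ester. Equilibration at C3 may be incomplete, and a slow ring opening and reclosure at the enolate stage could erode C2. The fallback sets out from 8 and comes back at 9. One ester is hydrolysed (KOH, 1 equiv, MeOH–H2O, 0 °C to rt, then acidification) to the malonic half-ester (2S,4Z)-4-(3,4-dimethoxybenzylidene)-3-(methoxycarbonyl)-2-(3,4,5-trimethoxyphenyl)oxolane-3-carboxylic acid F6 (C3 epimer immaterial). F6 is decarboxylated through its enol at much lower temperature (Cu2O cat., Et3N, MeCN, 60–80 °C), and the amine should equilibrate C3 to the 2,3-trans ester 9.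

3. Step 6. The C2 aryl group lies on the face from which hydrogen must come, so facial selectivity may be poor. The C2–O1 bond may be hydrogenolysed, and the catalyst may move the alkene into the ring before reduction. The fallback sets out from 11 and comes back at 12 without a new compound. Substrate control is replaced by catalyst control: asymmetric hydrogenation of the trisubstituted aryl alkene with H2 (50 bar) and [Ir(cod)(tBu-PHOX)][B(C6H3(CF3)2)4] in CH2Cl2 at rt, using the ligand antipode that proves matched to delivery anti to the C3 arm. This homogeneous catalyst neither cleaves benzylic C–O bonds nor migrates the alkene readily.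

**Further compounds**
F1 | step 2 | racemic dimethyl (4Z)-4-(3,4-dimethoxybenzylidene)-2-(3,4,5-trimethoxyphenyl)oxolane-3,3-dicarboxylate (both enantiomers) | COC(=O)C1(C(=O)OC)[C@H](c2cc(OC)c(OC)c(OC)c2)OC/C1=C\c1ccc(OC)c(OC)c1.COC(=O)C1(C(=O)OC)[C@@H](c2cc(OC)c(OC)c(OC)c2)OC/C1=C\c1ccc(OC)c(OC)c1
F2 | step 2 | racemic methyl (2R*,3R*,4Z)-4-(3,4-dimethoxybenzylidene)-2-(3,4,5-trimethoxyphenyl)oxolane-3-carboxylate (both enantiomers) | COC(=O)[C@H]1[C@H](c2cc(OC)c(OC)c(OC)c2)OC/C1=C\c1ccc(OC)c(OC)c1.COC(=O)[C@@H]1[C@@H](c2cc(OC)c(OC)c(OC)c2)OC/C1=C\c1ccc(OC)c(OC)c1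
F3 | step 2 | racemic [(2R*,3S*,4Z)-4-(3,4-dimethoxybenzylidene)-2-(3,4,5-trimethoxyphenyl)oxolan-3-yl]methanol (both enantiomers) | OC[C@H]1[C@H](c2cc(OC)c(OC)c(OC)c2)OC/C1=C\c1ccc(OC)c(OC)c1.OC[C@@H]1[C@@H](c2cc(OC)c(OC)c(OC)c2)OC/C1=C\c1ccc(OC)c(OC)c1
F4 | step 2 | [(2S,3R,4Z)-4-(3,4-dimethoxybenzylidene)-2-(3,4,5-trimethoxyphenyl)oxolan-3-yl]methyl acetate | CC(=O)OC[C@@H]1[C@@H](c2cc(OC)c(OC)c(OC)c2)OC/C1=C\c1ccc(OC)c(OC)c1
F5 | step 2 | [(2R,3S,4Z)-4-(3,4-dimethoxybenzylidene)-2-(3,4,5-trimethoxyphenyl)oxolan-3-yl]methyl acetate | CC(=O)OC[C@H]1[C@H](c2cc(OC)c(OC)c(OC)c2)OC/C1=C\c1ccc(OC)c(OC)c1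
F6 | step 3 | (2S,4Z)-4-(3,4-dimethoxybenzylidene)-3-(methoxycarbonyl)-2-(3,4,5-trimethoxyphenyl)oxolane-3-carboxylic acid (C3 epimer not assigned) | COC(=O)C1(C(=O)O)[C@H](c2cc(OC)c(OC)c(OC)c2)OC/C1=C\c1ccc(OC)c(OC)c1
F0 | step 6 | none | none
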